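Die ganze Planung beruht auf dem Schnitt der C1–C6-Bindung von ring A (C1 bears the exocyclic CH2; C2 and C3 are CH2; C4 is the carbinol; C5 is CMe2; C6 carries the side chain). The structural feature used is that C1 is trigonal and keeps its =CH2 throughout, while C6 sits next to quaternary C5, whose bond to C4 can come from an isobutyrate aldol. In one operation a vinyl radical at C1 attacks the enoate β-carbon C6 in the 6-exo mode, closing ring A and setting C6 from C4. The precursor is the open-chain 2-bromo-1-alkene bearing a C4 silyl ether and an E-enoate (12). Suzuki and allylation steps finish the chain.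

Key step: step 8

Assumption: the N-tosyl-D-valine/BH3 promoter is taken to deliver the ketene acetal to the Re face of aldehyde 5, as the usual transition-state model predicts; MTPA ester analysis of 8 should confirm this before material is carried on (the L-valine promoter would be used otherwise).

Step 1
Reactants: 1 tert-butyl acetate; 2 2,3-dibromopropene
Product: 4 tert-butyl 4-bromopent-4-enoate, via lithium enolate of tert-butyl acetate 3 (not isolated)
Conditions: LiN(i-Pr)2, THF, −78 °C; then 2, −78 to 0 °C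
Reagents that add atoms: none
Why: Ester enolate alkylation: the lithium enolate displaces the allylic bromide of 2 in an SN2 reaction while the vinylic bromide is inert, so C1 to C3 arrive with the radical precursor already installed.

Step 2
Reactants: 4 tert-butyl 4-bromopent-4-enoate
Product: 5 4-bromopent-4-enal
Conditions: iBu2AlH (1.1 equiv), CH2Cl2, −78 °C; MeOH, then aq. KNaC4H4O6 (tartrate)
Reagents that add atoms: none
Why: Partial reduction of an ester with an aluminium hydride: at −78 °C the tetrahedral aluminium hemiacetal of the tert-butyl ester should persist until work-up and then collapse to the aldehyde, and the vinyl bromide is not reduced.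

Step 3
Reactants: 5 4-bromopent-4-enal; 6 1-methoxy-2-methyl-1-(trimethylsiloxy)propene
Product: 8 methyl (3S)-6-bromo-3-hydroxy-2,2-dimethylhept-6-enoate, via trimethylsilyl ether of the aldol 7 (not isolated)
Conditions: N-Ts-D-valine (1.1 equiv), BH3·THF (1.0 equiv), CH2Cl2, 0 °C to rt; then 5 and 6, −78 °C; aq. NaHCO3, then 1 M HCl, THF
Reagents that add atoms: none
Why: Enantioselective Mukaiyama aldol: the oxazaborolidinone formed in the flask from N-tosyl-D-valine and BH3 binds the aldehyde and shields one face, so the ketene acetal should add to the Re face, which forms the C4–C5 bond and sets C4 as S.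

Step 4
Reactants: 8 methyl (3S)-6-bromo-3-hydroxy-2,2-dimethylhept-6-enoate
Product: 9 methyl (3S)-6-bromo-3-[(tert-butyldimethylsilyl)oxy]-2,2-dimethylhept-6-enoate
Conditions: TBSOTf, 2,6-lutidine, CH2Cl2, 0 °C
Reagents that add atoms: tert-butyldimethylsilyl triflate, CC(C)(C)[Si](C)(C)OS(=O)(=O)C(F)(F)F
Why: Silylation of an alcohol with a silyl triflate, which is reactive enough for the hindered carbinol beside the quaternary carbon; the ether blocks retro-aldol cleavage and later serves as the equatorial anchor in the ring closure.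

Step 5
Reactants: 9 methyl (3S)-6-bromo-3-[(tert-butyldimethylsilyl)oxy]-2,2-dimethylhept-6-enoate
Product: 10 (3S)-6-bromo-3-[(tert-butyldimethylsilyl)oxy]-2,2-dimethylhept-6-en-1-ol
Conditions: iBu2AlH (2.5 equiv), CH2Cl2, −78 to 0 °C
Reagents that add atoms: none
Why: Hydride reduction of the ester to the neopentyl primary alcohol, chosen over direct partial reduction because the outcome with this hindered ester is more predictable; silyl ether and vinyl bromide are inert.

Step 6
Reactants: 10 (3S)-6-bromo-3-[(tert-butyldimethylsilyl)oxy]-2,2-dimethylhept-6-en-1-ol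
Product: 11 (3S)-6-bromo-3-[(tert-butyldimethylsilyl)oxy]-2,2-dimethylhept-6-enal
Conditions: DMP, CH2Cl2, rt
Reagents that add atoms: none
Why: Dess–Martin oxidation gives the aldehyde under near-neutral conditions, and since the α-carbon is quaternary neither epimerisation nor β-elimination of the silyloxy group can occur.

Step 7
Reactants: 11 (3S)-6-bromo-3-[(tert-butyldimethylsilyl)oxy]-2,2-dimethylhept-6-enal
Product: 12 ethyl (2E,5S)-8-bromo-5-[(tert-butyldimethylsilyl)oxy]-4,4-dimethylnona-2,8-dienoate
Conditions: (EtO)2P(O)CH2CO2Et, NaH, THF, 0 °C to rt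
Reagents that add atoms: triethyl phosphonoacetate, CCOC(=O)CP(=O)(OCC)OCC
Why: Horner–Wadsworth–Emmons olefination of the non-enolisable aldehyde with the stabilised phosphonate anion should give the E-enoate selectively and installs the radical acceptor with C6 as its β-carbon.

Step 8
Reactants: 12 ethyl (2E,5S)-8-bromo-5-[(tert-butyldimethylsilyl)oxy]-4,4-dimethylnona-2,8-dienoate
Product: 13 ethyl 2-[(1R,3S)-3-[(tert-butyldimethylsilyl)oxy]-2,2-dimethyl-6-methylidenecyclohexyl]acetate
Conditions: Bu3SnH (1.3 equiv), AIBN (0.2 equiv), PhMe (0.01 M), 85 °C, syringe-pump addition over 6 h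
Reagents that add atoms: none
Why: The stannyl radical removes bromine from C1, the bent σ-type vinyl radical so formed attacks C6 of the enoate, and the α-ester radical at C7 is quenched by Bu3SnH, which carries the chain. The closest known reaction type is the tin hydride cyclisation of 2-bromo-1-alkenes onto electron-poor alkenes. Ring A closes 6-exo-trig, which brings the =CH2 group in intact under neutral conditions and so excludes isomerisation to the endocyclic alkene. C6 is set by C4: in the chair-like transition state the silyloxy group and the acrylate arm both lie equatorial, which should give the cis-(1R,3S) ring. The step needs 6-exo over 7-endo attack and ring closure faster than hydrogen transfer; the acceptor polarity steers the radical to C6, quaternary C5 folds the chain and has no hydrogen to lose in a 1,5-shift, and syringe-pump addition keeps the stannane dilute. Because the C7 radical is ester-stabilised, it is not expected to add back to the methylene and expand the ring.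

Step 9
Reactants: 13 ethyl 2-[(1R,3S)-3-[(tert-butyldimethylsilyl)oxy]-2,2-dimethyl-6-methylidenecyclohexyl]acetate
Product: 14 2-[(1R,3S)-3-[(tert-butyldimethylsilyl)oxy]-2,2-dimethyl-6-methylidenecyclohexyl]ethan-1-ol
Conditions: iBu2AlH (2.5 equiv), CH2Cl2, −78 to 0 °C
Reagents that add atoms: none
Why: Hydride reduction of the ester to the primary alcohol at low temperature, which leaves the 1,1-disubstituted alkene and the silyl ether untouched and does not affect C4 or C6.

Step 10
Reactants: 14 2-[(1R,3S)-3-[(tert-butyldimethylsilyl)oxy]-2,2-dimethyl-6-methylidenecyclohexyl]ethan-1-ol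
Product: 15 tert-butyl{[(1S,3R)-3-(2-iodoethyl)-2,2-dimethyl-4-methylidenecyclohexyl]oxy}dimethylsilane
Conditions: I2, PPh3, imidazole, CH2Cl2, 0 °C to rt
Reagents that add atoms: iodine, II
Why: Appel reaction in its iodine variant converts the unhindered primary alcohol through its alkoxyphosphonium salt into the iodide by SN2 displacement, under buffered conditions that spare the silyl ether and the exocyclic alkene.

Step 11
Reactants: 16 geraniol
Product: 17 geranyl acetate
Conditions: Ac2O, Et3N, DMAP (cat.), CH2Cl2, rt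
Reagents that add atoms: acetic anhydride, CC(=O)OC(C)=O
Why: Acylation of the alcohol with DMAP catalysis; the acetate deactivates the 2,3-alkene toward the peracid used next.

Step 12
Reactants: 17 geranyl acetate
Product: 18 (2E)-5-(3,3-dimethyloxiran-2-yl)-3-methylpent-2-en-1-yl acetate (racemic at the oxirane)
Conditions: mCPBA (1.05 equiv), CH2Cl2, 0 °C
Reagents that add atoms: 3-chloroperbenzoic acid, O=C(OO)c1cccc(Cl)c1
Why: Prilezhaev epoxidation: the electrophilic peracid selects the electron-rich terminal trisubstituted alkene over the 2,3-alkene, which is deactivated by the allylic acetate; the new stereocentre is racemic and is destroyed in the next step.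

Step 13
Reactants: 18 (2E)-5-(3,3-dimethyloxiran-2-yl)-3-methylpent-2-en-1-yl acetate
Product: 19 (2E)-3-methyl-6-oxohex-2-en-1-yl acetate
Conditions: H5IO6, THF/Et2O, 0 °C
Reagents that add atoms: none
Why: Periodic acid hydrolyses the epoxide and cleaves the glycol (Malaprade cleavage), releasing acetone and leaving the aldehyde whose carbon becomes C10, without touching the remaining alkene or the acetate.

Step 14
Reactants: 19 (2E)-3-methyl-6-oxohex-2-en-1-yl acetate
Product: 20 (2E)-3-methylhept-2-en-6-yn-1-ol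
Conditions: dimethyl (1-diazo-2-oxopropyl)phosphonate, K2CO3, MeOH, 0 °C to rt
Reagents that add atoms: dimethyl (1-diazo-2-oxopropyl)phosphonate, CC(=O)C(=[N+]=[N-])P(=O)(OC)OC
Why: Seyferth–Gilbert homologation in the Ohira–Bestmann variant turns the aldehyde into the terminal alkyne, and the same K2CO3/MeOH medium transesterifies the acetate, so the free allylic alcohol emerges without a separate deprotection.

Step 15
Reactants: 20 (2E)-3-methylhept-2-en-6-yn-1-ol
Product: 22 (2E)-3-methyloct-2-en-6-yn-1-ol, via dilithiated alkynol 21 (not isolated)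
Conditions: n-BuLi (2.1 equiv), THF, −78 to 0 °C; MeI (1.05 equiv), −78 °C to rt
Reagents that add atoms: iodomethane, CI
Why: Alkylation of a lithium acetylide: in the dianion the acetylide carbon is much more nucleophilic toward iodomethane than the lithium alkoxide in THF, so one equivalent of iodomethane should methylate carbon only.

Step 16
Reactants: 22 (2E)-3-methyloct-2-en-6-yn-1-ol
Product: 24 (2E,6E)-7-iodo-3-methylocta-2,6-dien-1-ol, via E-alkenylzirconocene 23 (not isolated)
Conditions: Cp2Zr(H)Cl (3 equiv), THF, 45 °C; then I2, 0 °C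
Reagents that add atoms: iodine, II
Why: Hydrozirconation followed by iodinolysis: syn addition of Zr–H across the 2-alkyne, equilibrated by excess hydride toward zirconium on the less hindered methyl-bearing carbon, and iodination with retention should give the E-2-iodo-2-alkene, while the trisubstituted alkene is too hindered to react.

Step 17
Reactants: 15 tert-butyl{[(1S,3R)-3-(2-iodoethyl)-2,2-dimethyl-4-methylidenecyclohexyl]oxy}dimethylsilane; 24 (2E,6E)-7-iodo-3-methylocta-2,6-dien-1-ol
Product: 27 (2E,6E)-9-[(1R,3S)-3-[(tert-butyldimethylsilyl)oxy]-2,2-dimethyl-6-methylidenecyclohexyl]-3,7-dimethylnona-2,6-dien-1-ol, via primary alkyllithium 25 (not isolated), via lithium borinate 26 (not isolated)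
Conditions: 15, t-BuLi (2.1 equiv), Et2O, −78 °C; B-methoxy-9-BBN, THF, −78 °C to rt; then 24, Pd(dppf)Cl2 (5 mol %), AsPh3, aq. K3PO4, DMF, rt
Reagents that add atoms: none
Why: B-alkyl Suzuki–Miyaura coupling: iodine–lithium exchange and trapping with B-methoxy-9-BBN give a borinate that transfers its primary alkyl group to the vinylpalladium species formed from 24, joining C8 to C9 with retention of the E geometry and without touching the free alcohol or the methylene.

Step 18
Reactants: 27 (2E,6E)-9-[(1R,3S)-3-[(tert-butyldimethylsilyl)oxy]-2,2-dimethyl-6-methylidenecyclohexyl]-3,7-dimethylnona-2,6-dien-1-ol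
Product: 28 (2E,6E)-9-[(1R,3S)-3-hydroxy-2,2-dimethyl-6-methylidenecyclohexyl]-3,7-dimethylnona-2,6-dien-1-ol
Conditions: Bu4NF (3 equiv), THF, 50 °C
Reagents that add atoms: none
Why: Fluoride-induced cleavage of the silyl ether, driven by the Si–F bond, should free the hindered C4 hydroxyl on warming; no other group in 27 reacts with Bu4NF.

Step 19
Reactants: 28 (2E,6E)-9-[(1R,3S)-3-hydroxy-2,2-dimethyl-6-methylidenecyclohexyl]-3,7-dimethylnona-2,6-dien-1-ol
Product: 29 (2E,6E)-9-[(1R,3S)-3-hydroxy-2,2-dimethyl-6-methylidenecyclohexyl]-3,7-dimethylnona-2,6-dien-1-yl methyl carbonate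
Conditions: ClCO2Me (1.1 equiv), pyridine, CH2Cl2, −20 to 0 °C
Reagents that add atoms: methyl chloroformate, COC(=O)Cl
Why: Chemoselective acylation with a chloroformate: the primary allylic alcohol reacts far faster than the secondary C4 alcohol, which is flanked by the quaternary carbon, so only the allylic carbonate should form.

Step 20
Reactants: 29 (2E,6E)-9-[(1R,3S)-3-hydroxy-2,2-dimethyl-6-methylidenecyclohexyl]-3,7-dimethylnona-2,6-dien-1-yl methyl carbonate; 30 4-hydroxy-6-methyl-2-pyrone
Product: 31 sartorypyrone D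
Conditions: 30 (2 equiv), Pd(PPh3)4 (5 mol %), THF, 50 °C
Reagents that add atoms: none
Why: Tsuji–Trost allylation: zerovalent palladium ionises the carbonate to a π-allyl complex with loss of CO2 and methoxide, which deprotonates the pyrone; the soft enolate attacks the unsubstituted allyl terminus through C3, any O-allyl product is re-ionised and drained to the C-allyl pyrone, and the 2E geometry and both stereocentres are untouched.

Compound list
1 | tert-butyl acetate | CC(=O)OC(C)(C)C | starting material
2 | 2,3-dibromopropene | C=C(Br)CBr | starting material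
3 | lithium enolate of tert-butyl acetate | C=C(O[Li])OC(C)(C)C | intermediate (not isolated)
4 | tert-butyl 4-bromopent-4-enoate | C=C(Br)CCC(=O)OC(C)(C)C | intermediate
5 | 4-bromopent-4-enal | C=C(Br)CCC=O | intermediate
6 | 1-methoxy-2-methyl-1-(trimethylsiloxy)propene | COC(O[Si](C)(C)C)=C(C)C | starting material
7 | methyl (3S)-6-bromo-2,2-dimethyl-3-(trimethylsilyloxy)hept-6-enoate | C=C(Br)CC[C@H](O[Si](C)(C)C)C(C)(C)C(=O)OC | intermediate (not isolated)
8 | methyl (3S)-6-bromo-3-hydroxy-2,2-dimethylhept-6-enoate | C=C(Br)CC[C@H](O)C(C)(C)C(=O)OC | intermediate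
9 | methyl (3S)-6-bromo-3-[(tert-butyldimethylsilyl)oxy]-2,2-dimethylhept-6-enoate | C=C(Br)CC[C@H](O[Si](C)(C)C(C)(C)C)C(C)(C)C(=O)OC | intermediate
10 | (3S)-6-bromo-3-[(tert-butyldimethylsilyl)oxy]-2,2-dimethylhept-6-en-1-ol | C=C(Br)CC[C@H](O[Si](C)(C)C(C)(C)C)C(C)(C)CO | intermediate
11 | (3S)-6-bromo-3-[(tert-butyldimethylsilyl)oxy]-2,2-dimethylhept-6-enal | C=C(Br)CC[C@H](O[Si](C)(C)C(C)(C)C)C(C)(C)C=O | intermediate
12 | ethyl (2E,5S)-8-bromo-5-[(tert-butyldimethylsilyl)oxy]-4,4-dimethylnona-2,8-dienoate | C=C(Br)CC[C@H](O[Si](C)(C)C(C)(C)C)C(C)(C)/C=C/C(=O)OCC | intermediate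
13 | ethyl 2-[(1R,3S)-3-[(tert-butyldimethylsilyl)oxy]-2,2-dimethyl-6-methylidenecyclohexyl]acetate | C=C1CC[C@H](O[Si](C)(C)C(C)(C)C)C(C)(C)[C@@H]1CC(=O)OCC | intermediate
14 | 2-[(1R,3S)-3-[(tert-butyldimethylsilyl)oxy]-2,2-dimethyl-6-methylidenecyclohexyl]ethan-1-ol | C=C1CC[C@H](O[Si](C)(C)C(C)(C)C)C(C)(C)[C@@H]1CCO | intermediate
15 | tert-butyl{[(1S,3R)-3-(2-iodoethyl)-2,2-dimethyl-4-methylidenecyclohexyl]oxy}dimethylsilane | C=C1CC[C@H](O[Si](C)(C)C(C)(C)C)C(C)(C)[C@@H]1CCI | intermediate
16 | geraniol | CC(C)=CCC/C(C)=C/CO | starting material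
17 | geranyl acetate | CC(C)=CCC/C(C)=C/COC(C)=O | intermediate
18 | (2E)-5-(3,3-dimethyloxiran-2-yl)-3-methylpent-2-en-1-yl acetate (racemic at the oxirane) | CC1(C)OC1CC/C(C)=C/COC(C)=O | intermediate
19 | (2E)-3-methyl-6-oxohex-2-en-1-yl acetate | O=CCC/C(C)=C/COC(C)=O | intermediate
20 | (2E)-3-methylhept-2-en-6-yn-1-ol | C#CCC/C(C)=C/CO | intermediate
21 | dilithium (2E)-3-methylhept-2-en-6-yn-7-id-1-olate | [Li]C#CCC/C(C)=C/CO[Li] | intermediate (not isolated)
22 | (2E)-3-methyloct-2-en-6-yn-1-ol | CC#CCC/C(C)=C/CO | intermediate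
23 | (2E,6E)-7-(chlorozirconocenyl)-3-methylocta-2,6-dien-1-yl zirconocene chloride alkoxide (cyclopentadienyl rings drawn σ-bound) | C/C(=C\CC/C(C)=C/CO[Zr](Cl)(C1C=CC=C1)C1C=CC=C1)[Zr](Cl)(C1C=CC=C1)C1C=CC=C1 | intermediate (not isolated)
24 | (2E,6E)-7-iodo-3-methylocta-2,6-dien-1-ol | I/C(C)=C/CC/C(C)=C/CO | intermediate
25 | {2-[(1R,3S)-3-[(tert-butyldimethylsilyl)oxy]-2,2-dimethyl-6-methylidenecyclohexyl]ethyl}lithium | C=C1CC[C@H](O[Si](C)(C)C(C)(C)C)C(C)(C)[C@@H]1CC[Li] | intermediate (not isolated)
26 | lithium B-{2-[(1R,3S)-3-[(tert-butyldimethylsilyl)oxy]-2,2-dimethyl-6-methylidenecyclohexyl]ethyl}-B-methoxy-9-borabicyclo[3.3.1]nonan-9-uide | C=C1CC[C@H](O[Si](C)(C)C(C)(C)C)C(C)(C)[C@@H]1CC[B-]1(OC)C2CCCC1CCC2.[Li+] | intermediate (not isolated)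
27 | (2E,6E)-9-[(1R,3S)-3-[(tert-butyldimethylsilyl)oxy]-2,2-dimethyl-6-methylidenecyclohexyl]-3,7-dimethylnona-2,6-dien-1-ol | C=C1CC[C@H](O[Si](C)(C)C(C)(C)C)C(C)(C)[C@@H]1CC/C(C)=C/CC/C(C)=C/CO | intermediate
28 | (2E,6E)-9-[(1R,3S)-3-hydroxy-2,2-dimethyl-6-methylidenecyclohexyl]-3,7-dimethylnona-2,6-dien-1-ol | C=C1CC[C@H](O)C(C)(C)[C@@H]1CC/C(C)=C/CC/C(C)=C/CO | intermediate
29 | (2E,6E)-9-[(1R,3S)-3-hydroxy-2,2-dimethyl-6-methylidenecyclohexyl]-3,7-dimethylnona-2,6-dien-1-yl methyl carbonate | C=C1CC[C@H](O)C(C)(C)[C@@H]1CC/C(C)=C/CC/C(C)=C/COC(=O)OC | intermediate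
30 | 4-hydroxy-6-methyl-2-pyrone | Cc1cc(O)cc(=O)o1 | starting material
31 | sartorypyrone D, 4-hydroxy-3-[(2E,6E)-9-[(1R,3S)-3-hydroxy-2,2-dimethyl-6-methylidenecyclohexyl]-3,7-dimethylnona-2,6-dien-1-yl]-6-methyl-2H-pyran-2-one | C=C1CC[C@H](O)C(C)(C)[C@@H]1CC/C(C)=C/CC/C(C)=C/Cc1c(O)cc(C)oc1=O | target

Total step count: 20. Longest linear sequence: 14 steps (steps 1 to 10 and 17 to 20); the geraniol branch (steps 11 to 16) adds 6.

Steps most likely to fail

1. Step 8. What may go wrong: hydrogen transfer from the stannane to the vinyl radical before it closes (plain debromination), or weak transmission of the C4 configuration to C6 at 85 °C. Fallback: a polar ring closure at low temperature, setting out from aldehyde 11. Horner–Wadsworth–Emmons olefination with tert-butyl diethylphosphonoacetate (NaH, THF) should give tert-butyl (2E,5S)-8-bromo-5-[(tert-butyldimethylsilyl)oxy]-4,4-dimethylnona-2,8-dienoate F1. Bromine–lithium exchange with t-BuLi (2.1 equiv, THF/Et2O, −100 to −78 °C) then generates the C1 vinyllithium, which should add 6-exo to the enoate (halogen–metal exchange-initiated intramolecular conjugate addition; the tert-butyl ester resists direct attack). Protonation should give tert-butyl 2-[(1R,3S)-3-[(tert-butyldimethylsilyl)oxy]-2,2-dimethyl-6-methylidenecyclohexyl]acetate F2. LiAlH4 (THF, 0 °C) reduces F2 and the route is rejoined at alcohol 14.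

2. Step 16. What may go wrong: incomplete regiochemical equilibration of the alkenylzirconium, so that iodine also enters at C6 and a regioisomer that is hard to separate is carried into the coupling. Fallback: build the trisubstituted alkene by two stereospecific couplings on a 1,1-dibromoalkene, setting out from aldehyde 19 and iodide 15. Corey–Fuchs dibromoolefination of 19 (CBr4, PPh3, CH2Cl2, 0 °C) should give (2E)-7,7-dibromo-3-methylhepta-2,6-dien-1-yl acetate F3. Alkyllithium 25, made from 15 as in step 17, is transmetallated with ZnBr2 to {2-[(1R,3S)-3-[(tert-butyldimethylsilyl)oxy]-2,2-dimethyl-6-methylidenecyclohexyl]ethyl}zinc bromide F4. Negishi coupling of F4 with F3 under PdCl2(DPEphos) catalysis should replace only the bromine trans to the chain and give (2E,6Z)-7-bromo-9-[(1R,3S)-3-[(tert-butyldimethylsilyl)oxy]-2,2-dimethyl-6-methylidenecyclohexyl]-3-methylnona-2,6-dien-1-yl acetate F5. Methylation with Me2Zn and Pd(P(t-Bu)3)2, a coupling that proceeds with retention, should give (2E,6E)-9-[(1R,3S)-3-[(tert-butyldimethylsilyl)oxy]-2,2-dimethyl-6-methylidenecyclohexyl]-3,7-dimethylnona-2,6-dien-1-yl acetate F6. K2CO3 in MeOH removes the acetate and the route is rejoined at alcohol 27.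

3. Step 20. What may go wrong: competing O-allylation and double allylation of the ambident pyrone anion. Fallback: allylate a β-keto ester and build the pyrone ring afterwards, setting out from carbonate 29. Pd(PPh3)4-catalysed allylation of methyl acetoacetate (THF, rt) should give methyl (4E,8E)-2-acetyl-11-[(1R,3S)-3-hydroxy-2,2-dimethyl-6-methylidenecyclohexyl]-5,9-dimethylundeca-4,8-dienoate F7. LiN(i-Pr)2 (3.2 equiv, THF, −78 to 0 °C) forms the trilithium alkoxide dienolate of F7 F8, which is acylated at its terminal carbon with N-methoxy-N-methylacetamide to give methyl (4E,8E)-11-[(1R,3S)-3-hydroxy-2,2-dimethyl-6-methylidenecyclohexyl]-5,9-dimethyl-2-(3-oxobutanoyl)undeca-4,8-dienoate F9. DBU in refluxing PhMe lactonises F9 with loss of methanol and the route is rejoined at target 31.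

Further compounds
F1 | step 8 | tert-butyl (2E,5S)-8-bromo-5-[(tert-butyldimethylsilyl)oxy]-4,4-dimethylnona-2,8-dienoate | C=C(Br)CC[C@H](O[Si](C)(C)C(C)(C)C)C(C)(C)/C=C/C(=O)OC(C)(C)C
F2 | step 8 | tert-butyl 2-[(1R,3S)-3-[(tert-butyldimethylsilyl)oxy]-2,2-dimethyl-6-methylidenecyclohexyl]acetate | C=C1CC[C@H](O[Si](C)(C)C(C)(C)C)C(C)(C)[C@@H]1CC(=O)OC(C)(C)C
F3 | step 16 | (2E)-7,7-dibromo-3-methylhepta-2,6-dien-1-yl acetate | BrC(Br)=CCC/C(C)=C/COC(C)=O
F4 | step 16 | {2-[(1R,3S)-3-[(tert-butyldimethylsilyl)oxy]-2,2-dimethyl-6-methylidenecyclohexyl]ethyl}zinc bromide | C=C1CC[C@H](O[Si](C)(C)C(C)(C)C)C(C)(C)[C@@H]1CC[Zn]Br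
F5 | step 16 | (2E,6Z)-7-bromo-9-[(1R,3S)-3-[(tert-butyldimethylsilyl)oxy]-2,2-dimethyl-6-methylidenecyclohexyl]-3-methylnona-2,6-dien-1-yl acetate | C=C1CC[C@H](O[Si](C)(C)C(C)(C)C)C(C)(C)[C@@H]1CC/C(Br)=C/CC/C(C)=C/COC(C)=O
F6 | step 16 | (2E,6E)-9-[(1R,3S)-3-[(tert-butyldimethylsilyl)oxy]-2,2-dimethyl-6-methylidenecyclohexyl]-3,7-dimethylnona-2,6-dien-1-yl acetate | C=C1CC[C@H](O[Si](C)(C)C(C)(C)C)C(C)(C)[C@@H]1CC/C(C)=C/CC/C(C)=C/COC(C)=O
F7 | step 20 | methyl (4E,8E)-2-acetyl-11-[(1R,3S)-3-hydroxy-2,2-dimethyl-6-methylidenecyclohexyl]-5,9-dimethylundeca-4,8-dienoate | C=C1CC[C@H](O)C(C)(C)[C@@H]1CC/C(C)=C/CC/C(C)=C/CC(C(C)=O)C(=O)OC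
F8 | step 20 | trilithium alkoxide dienolate of F7 | C=C1CC[C@H](O[Li])C(C)(C)[C@@H]1CC/C(C)=C/CC/C(C)=C/CC(C(=C)O[Li])=C(OC)O[Li]
F9 | step 20 | methyl (4E,8E)-11-[(1R,3S)-3-hydroxy-2,2-dimethyl-6-methylidenecyclohexyl]-5,9-dimethyl-2-(3-oxobutanoyl)undeca-4,8-dienoate | C=C1CC[C@H](O)C(C)(C)[C@@H]1CC/C(C)=C/CC/C(C)=C/CC(C(=O)CC(C)=O)C(=O)OC
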